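**Overview** (germacrane numbering: C1 ketone, C4/C5 epoxide, C6 lactone carbinol, C7 spiro carbon, C8 ester carbinol, C9 CH2, C10 ether carbon, C11=C13 methylene, C12 lactone C=O; O7 = oxolane oxygen)

- **Cuts, in retrosynthetic order:** C8–O ester, then C8–H (ketone reduction), then O7–C7 (transannular SN2′, which also creates C11=C13), then the N–O helper. Next come C8–C9 and O7–C10 together (nitrile oxide plus isopropenyl ketone), C7–vinyl and C11–C13 (cuprate/CH2O), C6–C7 (acetylide), and the epoxide oxygen.
- **Forward order:** the nerol chain is built first, then the butenolide. One step then closes the isoxazoline and the ten-membered carbocycle. After that the oxolane and the α-methylene lactone form together, and the ester goes on last.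
- **Enabling feature:** the oxolane segment C8(O)–C9H2–C10(O)(CH3)(acyl) is 1,3-dioxygenated, which is an isoxazoline retron. C10 with its methyl and its C1 acyl group is an isopropenyl ketone. C7 is the β-carbon of the lactone, so the nitrile-oxide oxygen, once freed from nitrogen, can become O7.
- **Stereochemistry:** C4/C5 come from catalytic asymmetric epoxidation and C6 from Felkin–Anh addition. C10 is set by the tether in the cycloaddition, C7 by transannular delivery, and C8 by CBS reduction.

Key step: step 8

Remark: the C–OOH carbon of 8 and the ozonide carbon of 10 are epimer mixtures that disappear in the same flask, so their SMILES leave these centres open.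

**Step 1**
Reactants: 1 nerol
Product: 2 (2S,3R)-2,3-epoxynerol
Conditions: Ti(OiPr)4 (cat.), L-(+)-DET (cat.), t-BuOOH, 4 Å MS, CH2Cl2, −20 °C
Reagents that add atoms: tert-butyl hydroperoxide, CC(C)(C)OO
Why: Katsuki–Sharpless asymmetric epoxidation touches only the allylic-alcohol alkene, and with L-(+)-tartrate it delivers oxygen to the face that gives 4R,5S, the Z geometry fixing the cis-epoxide.

**Step 2**
Reactants: 2 (2S,3R)-2,3-epoxynerol
Product: 3 epoxy aldehyde
Conditions: TEMPO (cat.), PhI(OAc)2, CH2Cl2, 0 °C to rt
Reagents that add atoms: none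
Why: Oxoammonium (TEMPO/PhI(OAc)2) oxidation of a primary alcohol stops at the aldehyde and leaves the epoxide, the alkene and the α-stereocentre untouched.

**Step 3**
Reactants: 4 ethyl propiolate; 3 epoxy aldehyde
Product: 5 γ-hydroxy ynoate
Conditions: 4, LDA, THF, −78 °C; then 3, −78 °C; aq NH4Cl
Reagents that add atoms: none
Why: 1,2-Addition of a lithium acetylide to an α,β-epoxy aldehyde under Felkin–Anh control (C5–O perpendicular to C=O, attack anti to it past H5) should place the C6 oxygen anti to the epoxide oxygen, as the target requires.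

**Step 4**
Reactants: 5 γ-hydroxy ynoate
Product: 7 4-vinyl-3-(hydroxymethyl)butenolide, via open-chain Z-hydroxy ester 6 (not isolated)
Conditions: CH2=CHMgBr, CuI·2LiCl, THF, −78 °C; CH2O (monomer in THF), −78 to −30 °C; aq NH4Cl; PPTS (cat.), CH2Cl2, rt
Reagents that add atoms: vinylmagnesium bromide, C=C[Mg]Br; formaldehyde, C=O
Why: Copper-mediated conjugate addition puts the vinyl group on C7, and the allenolate is trapped by formaldehyde at C11 from the side of the smaller vinyl group (tandem 1,4-addition–aldol), so the ester ends cis to C6 and lactonises without touching any stereocentre.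

**Step 5**
Reactants: 7 4-vinyl-3-(hydroxymethyl)butenolide
Product: 9 enone acetate, via allylic hydroperoxide 8 (not isolated)
Conditions: O2, TPP (cat.), hν, CH2Cl2, 0 °C; then Ac2O, pyridine, DMAP (cat.), 0 °C to rt
Reagents that add atoms: oxygen, O=O; acetic anhydride, CC(=O)OC(C)=O
Why: The Schenck ene reaction attacks the only electron-rich trisubstituted alkene, and Kornblum–DeLaMare dehydration of the secondary hydroperoxide gives the isopropenyl ketone while the same reagent acetylates the primary alcohol (the regioisomeric tertiary hydroperoxide cannot dehydrate and is separated).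

**Step 6**
Reactants: 9 enone acetate
Product: 11 4-formylbutenolide, via secondary ozonide 10 (not isolated)
Conditions: O3 (1 equiv, Sudan Red 7B end point), CH2Cl2, −78 °C; Me2S
Reagents that add atoms: ozone, [O-][O+]=O
Why: In this chemoselective ozonolysis the monosubstituted terminal alkene of the dienoate is the least deactivated π bond, the α-substituted enone and the tetrasubstituted butenolide alkene being poorer partners for the electrophilic ozone.

**Step 7**
Reactants: 11 4-formylbutenolide
Product: 12 (E)-aldoxime
Conditions: NH2OH·HCl, NaOAc, EtOH–THF, 0 °C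
Reagents that add atoms: hydroxylamine hydrochloride, NO.Cl
Why: Buffered oxime condensation takes place at the far more electrophilic aldehyde ahead of the hindered conjugated ketone, and the mild buffer avoids deprotonation at C6.

**Step 8**
Reactants: 12 (E)-aldoxime
Product: 15 bridged isoxazoline, via hydroximoyl chloride 13 (not isolated), via nitrile oxide 14 (not isolated)
Conditions: NCS, DMF, 0 °C to rt; then slow addition to KHCO3 (solid), EtOAc, ca. 1 mM, 40 °C
Reagents that add atoms: none
Why: NCS chlorinates the aldoxime to 13, solid KHCO3 releases nitrile oxide 14 slowly, and the dipole adds to the tethered isopropenyl ketone in a concerted [π4s+π2s] step, an intramolecular nitrile oxide–olefin cycloaddition (INOC), a reaction type known for ω-alkenyl nitrile oxides up to macrocycles. As with every 1,1-disubstituted alkene the dipole carbon C8 bonds to the CH2 terminus C9 and the dipole oxygen to the fully substituted C10, so the 2-isoxazoline closes by cycloaddition and the ten-membered carbocycle C1–C10 closes at the same time in the bridged mode (C8–C9–C10 common to both rings). The forming isoxazoline stays coplanar with the butenolide to keep the C7=C11/C8=N conjugation, so the alkene has to come in along the C6 edge of the butenolide. The tether leaves C6 on the face that carries C5 and the cis-epoxide turns it back, which places C1 on that face and the C10 methyl on the other and should give 10R. The step needs intramolecular reaction to beat dimerisation to the furoxan, which slow heterogeneous release at high dilution secures, and it needs one alkene only, which holds because the butenolide alkene is tetrasubstituted and conjugated to the dipole while the terminal enone alkene is the only accessible dipolarophile. The epoxide, the allylic acetate, the lactone and the ketone are inert to these nearly neutral conditions.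

**Step 9**
Reactants: 15 bridged isoxazoline
Product: 17 β-hydroxy ketone, via β-hydroxy imine 16 (not isolated)
Conditions: Mo(CO)6, MeCN–H2O (15:1), 80 °C
Reagents that add atoms: water, O
Why: Molybdenum hexacarbonyl-mediated reductive N–O cleavage of a 2-isoxazoline followed by imine hydrolysis unmasks the β-ketol, removes the nitrogen helper and leaves the C10–O bond and all stereocentres in place.

**Step 10**
Reactants: 17 β-hydroxy ketone
Product: 18 oxolan-3-one with α-methylene lactone
Conditions: DABCO, MeCN, 0 °C to rt
Reagents that add atoms: none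
Why: Transannular 5-exo oxa-Michael addition to C7 with E1cB loss of acetate (SN2′, the reactivity of Baylis–Hillman-type allylic acetates) closes the oxolane and creates C11=C13, the ten-membered ring holding the C10 hydroxyl on the C5 face of the butenolide so that O7 ends cis to C5.

**Step 11**
Reactants: 18 oxolan-3-one with α-methylene lactone
Product: 19 C8 alcohol
Conditions: (R)-Me-CBS (cat.), BH3·SMe2, THF, −40 °C; MeOH
Reagents that add atoms: none
Why: Corey–Bakshi–Shibata reduction distinguishes the quaternary C7 (large) from C9H2 (small) and with the (R)-catalyst should give 8S, the α-alkoxy five-membered ketone reacting ahead of the C1 ketone, which sits in the medium ring next to a quaternary carbon.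

**Step 12**
Reactants: 19 C8 alcohol
Product: 20 target CNP0241021.1
Conditions: methacrylic anhydride, Et3N, DMAP (cat.), CH2Cl2, 0 °C to rt
Reagents that add atoms: methacrylic anhydride, C=C(C)C(=O)OC(=O)C(C)=C
Why: DMAP-catalysed acylation (Steglich-type acyl transfer) of the only free hydroxyl proceeds with retention at C8 and gives the target.

**Compound list**

1 | nerol, (2Z)-3,7-dimethylocta-2,6-dien-1-ol | CC(C)=CCC/C(C)=C\CO | starting material
2 | [(2S,3R)-3-methyl-3-(4-methylpent-3-en-1-yl)oxiran-2-yl]methanol | OC[C@@H]1O[C@]1(C)CCC=C(C)C | intermediate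
3 | (2R,3R)-3-methyl-3-(4-methylpent-3-en-1-yl)oxirane-2-carbaldehyde | O=C[C@@H]1O[C@]1(C)CCC=C(C)C | intermediate
4 | ethyl propiolate | C#CC(=O)OCC | starting material
5 | ethyl (4S)-4-hydroxy-4-[(2S,3R)-3-methyl-3-(4-methylpent-3-en-1-yl)oxiran-2-yl]but-2-ynoate | CCOC(=O)C#C[C@H](O)[C@@H]1O[C@]1(C)CCC=C(C)C | intermediate
6 | ethyl (2Z)-2-(hydroxymethyl)-3-{(S)-hydroxy[(2S,3R)-3-methyl-3-(4-methylpent-3-en-1-yl)oxiran-2-yl]methyl}penta-2,4-dienoate | CCOC(=O)/C(CO)=C(/C=C)[C@H](O)[C@@H]1O[C@]1(C)CCC=C(C)C | intermediate
7 | (5S)-4-ethenyl-3-(hydroxymethyl)-5-[(2S,3R)-3-methyl-3-(4-methylpent-3-en-1-yl)oxiran-2-yl]furan-2(5H)-one | C=CC1=C(CO)C(=O)O[C@@H]1[C@@H]2O[C@]2(C)CCC=C(C)C | intermediate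
8 | as 7, side chain 3-hydroperoxy-4-methylpent-4-en-1-yl (C–OOH epimers) | C=CC1=C(CO)C(=O)O[C@@H]1[C@@H]2O[C@]2(C)CCC(OO)C(C)=C | intermediate
9 | {(5S)-4-ethenyl-5-[(2S,3R)-3-methyl-3-(4-methyl-3-oxopent-4-en-1-yl)oxiran-2-yl]-2-oxo-2,5-dihydrofuran-3-yl}methyl acetate | C=CC1=C(COC(C)=O)C(=O)O[C@@H]1[C@@H]2O[C@]2(C)CCC(=O)C(C)=C | intermediate
10 | as 9, vinyl group replaced by 1,2,4-trioxolan-3-yl (epimers) | C1OC(OO1)C1=C(COC(C)=O)C(=O)O[C@@H]1[C@@H]2O[C@]2(C)CCC(=O)C(C)=C | intermediate
11 | {(5S)-4-formyl-5-[(2S,3R)-3-methyl-3-(4-methyl-3-oxopent-4-en-1-yl)oxiran-2-yl]-2-oxo-2,5-dihydrofuran-3-yl}methyl acetate | O=CC1=C(COC(C)=O)C(=O)O[C@@H]1[C@@H]2O[C@]2(C)CCC(=O)C(C)=C | intermediate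
12 | (E)-oxime of 11 | O/N=C/C1=C(COC(C)=O)C(=O)O[C@@H]1[C@@H]2O[C@]2(C)CCC(=O)C(C)=C | intermediate
13 | (Z)-hydroximoyl chloride of 12 | O/N=C(\Cl)C1=C(COC(C)=O)C(=O)O[C@@H]1[C@@H]2O[C@]2(C)CCC(=O)C(C)=C | intermediate
14 | nitrile oxide at C8 | [O-][N+]#CC1=C(COC(C)=O)C(=O)O[C@@H]1[C@@H]2O[C@]2(C)CCC(=O)C(C)=C | intermediate
15 | (4R,5S,6S,10R)-isoxazoline: ten-membered carbocycle C1–C10 bridged by C8=N–O–C10, with 1-oxo, 4,5-cis-epoxide, 7(11)-en-12,6-olide and 13-acetoxy | C1[C@@]2(C)ON=C1C1=C(COC(C)=O)C(=O)O[C@@H]1[C@@H]1O[C@]1(C)CCC2=O | intermediate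
16 | (4R,5S,6S,10R)-10-hydroxy-8-imine of the same carbocycle | N=C1C[C@@](C)(O)C(=O)CC[C@@]2(C)O[C@H]2[C@H]2OC(=O)C(COC(C)=O)=C12 | intermediate
17 | (4R,5S,6S,10R)-13-acetoxy-4,5-epoxy-10-hydroxy-1,8-dioxogermacr-7(11)-en-12,6-olide | O=C1C[C@@](C)(O)C(=O)CC[C@@]2(C)O[C@H]2[C@H]2OC(=O)C(COC(C)=O)=C12 | intermediate
18 | (4R,5S,6R,7R,10R)-4,5:7,10-diepoxy-1,8-dioxogermacr-11(13)-en-12,6-olide | O=C1C[C@@]2(C)O[C@@]13C(=C)C(=O)O[C@@H]3[C@@H]1O[C@]1(C)CCC2=O | intermediate
19 | (4R,5S,6R,7S,8S,10R)-4,5:7,10-diepoxy-8-hydroxy-1-oxogermacr-11(13)-en-12,6-olide | O[C@H]1C[C@@]2(C)O[C@@]13C(=C)C(=O)O[C@@H]3[C@@H]1O[C@]1(C)CCC2=O | intermediate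
20 | CNP0241021.1, 8-O-methacrylate of 19 | C=C(C)C(=O)O[C@H]1C[C@@]2(C)O[C@@]13C(=C)C(=O)O[C@@H]3[C@@H]1O[C@]1(C)CCC2=O | target

Total step count: 12. Longest linear sequence: 12 steps, from nerol.

**Steps most likely to fail**

**Step 8.** The ten-membered ring may close too slowly, so that dimerisation of the dipole takes over, or the alkene may be attacked on the other face. The fallback sets out from 9 and returns at 17.
- The vinyl group of 9 would be oxidised under Tsuji–Wacker conditions (PdCl2, CuCl, O2, DMF–H2O) to the 4-acetylbutenolide F1.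
- Ozonolysis of the remaining isopropenyl group (O3; Me2S) would give the 1,2-diketone F2.
- An enamine-mediated intramolecular aldol addition (the enantiomer of proline that gives 10R, DMSO, high dilution) of the acetyl CH3 to the methyl-side carbonyl of the diketone would close the carbocycle and give 17. In this variant C9 comes from the former vinyl terminus.

**Step 10.** Retro-aldol cleavage of the tertiary β-ketol, or deprotonation at C6 with opening of the neighbouring epoxide, may outrun the hindered C–O bond formation. The fallback sets out from 17 and returns at 20.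
- The C8 ketone would first be reduced under CBS conditions to the allylic 8,10-diol F3.
- The secondary hydroxyl would be acylated selectively with methacrylic anhydride to the 8-methacrylate F4.
- The oxolane would then be closed under base-free Tsuji–Trost conditions (Pd(PPh3)4, THF) through the C7–C11–C13 π-allyl complex. Five-membered ring formation directs the tertiary hydroxyl to C7 and gives 20.

**Step 4.** Trapping of the allenolate by formaldehyde may be incomplete, the alkene geometry may be lost, or the organometallic may attack the epoxide. The fallback sets out from 5 and returns at 7.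
- The cuprate adduct would be quenched with iodine and lactonised to the 3-iodo-4-vinylbutenolide F5.
- A Stille coupling with (tributylstannyl)methanol (Pd(PPh3)4, dioxane, 80 °C) would install the C13 hydroxymethyl group and give 7.

**Further compounds**

F1 | step 8 | {(5S)-4-acetyl-5-[(2S,3R)-3-methyl-3-(4-methyl-3-oxopent-4-en-1-yl)oxiran-2-yl]-2-oxo-2,5-dihydrofuran-3-yl}methyl acetate | CC(=O)C1=C(COC(C)=O)C(=O)O[C@@H]1[C@@H]2O[C@]2(C)CCC(=O)C(C)=C
F2 | step 8 | {(5S)-4-acetyl-5-[(2S,3R)-3-(3,4-dioxopentyl)-3-methyloxiran-2-yl]-2-oxo-2,5-dihydrofuran-3-yl}methyl acetate | CC(=O)C1=C(COC(C)=O)C(=O)O[C@@H]1[C@@H]2O[C@]2(C)CCC(=O)C(C)=O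
F3 | step 10 | (4R,5S,6S,8S,10R)-13-acetoxy-4,5-epoxy-8,10-dihydroxy-1-oxogermacr-7(11)-en-12,6-olide | O[C@H]1C[C@@](C)(O)C(=O)CC[C@@]2(C)O[C@H]2[C@H]2OC(=O)C(COC(C)=O)=C12
F4 | step 10 | 8-O-methacrylate of F3 | C=C(C)C(=O)O[C@H]1C[C@@](C)(O)C(=O)CC[C@@]2(C)O[C@H]2[C@H]2OC(=O)C(COC(C)=O)=C12
F5 | step 4 | (5S)-4-ethenyl-3-iodo-5-[(2S,3R)-3-methyl-3-(4-methylpent-3-en-1-yl)oxiran-2-yl]furan-2(5H)-one | C=CC1=C(I)C(=O)O[C@@H]1[C@@H]2O[C@]2(C)CCC=C(C)C
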